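The route rests on cutting quinone ring C into a two-carbon piece (C6, which carries the ring B aryloxy oxygen, plus carbonyl carbon C1) and a four-carbon piece (C2 with isopropyl, C3-H, carbonyl carbon C4, C5 with methyl). A Diels–Alder reaction between a 3-aryloxypropynal and a 2-silyloxy-1,3-diene forms C1–C2 and C5–C6 at once, and DDQ in the same flask aromatises the adduct. The step exploits the para relation of the oxygen-bearing carbons C1 and C4 and the donor oxygen on C6, which polarise both partners in the same sense. The formyl group on C1 activates the alkyne and is later exchanged for oxygen by Dakin oxidation.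

Key step: step 10

Labels: ring A is the terminal 2-isopropyl-4-methoxy-5-methylphenoxy ring, ring B the central ring and ring C the quinone. Ar = 2-(2-isopropyl-4-methoxy-5-methylphenoxy)-6-isopropyl-4-methoxy-3-methylphenyl (rings A and B together).
Remark on the chemistry: the target has no stereocentre. The Diels–Alder adduct is racemic (relative configuration drawn) and loses both stereocentres within the same step.

Step 1
Reactants: 1 4-bromo-2-isopropyl-5-methylphenol (4-bromothymol)
Product: 2 2-isopropyl-4-methoxy-5-methylphenol (4-methoxythymol)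
Conditions: NaOMe (5 equiv), CuBr (15 mol %), MeOH/DMF, 110 °C; aq. HCl work-up
Reagents that add atoms: sodium methoxide, [Na+].[O-]C
Why: Ullmann-type copper-catalysed methoxylation should replace the aryl bromide by methoxide while the phenol rides along as its sodium salt and is set free again on acidic work-up.

Step 2
Reactants: 2 2-isopropyl-4-methoxy-5-methylphenol
Product: 4 2-bromo-6-isopropyl-3-methyl-1,4-benzoquinone, via bromophenol 3 (not isolated)
Conditions: NBS (1.0 equiv), MeCN, 0 °C; then H2O, PhI(OAc)2 (1.1 equiv), 0 °C to rt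
Reagents that add atoms: N-bromosuccinimide, O=C1CCC(=O)N1Br; water, O
Why: Electrophilic aromatic bromination should go to the only free position ortho to the strongly directing OH (the other free CH is squeezed between isopropyl and methoxy), and hypervalent-iodine oxidative demethylation of the 4-methoxyphenol 3 in water should then give the quinone with bromine fixed next to the methyl-bearing carbon.

Step 3
Reactants: 2 2-isopropyl-4-methoxy-5-methylphenol; 4 2-bromo-6-isopropyl-3-methyl-1,4-benzoquinone
Product: 5 2-(2-isopropyl-4-methoxy-5-methylphenoxy)-6-isopropyl-3-methyl-1,4-benzoquinone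
Conditions: Cs2CO3 (1.2 equiv), MeCN, 0 °C to rt, Ar
Reagents that add atoms: none
Why: Addition–elimination (vinylogous nucleophilic acyl substitution) of the caesium phenoxide of 2 at the bromine-bearing quinone carbon should form the ring A–ring B diaryl ether, the remaining quinone CH being shielded by the neighbouring isopropyl group.

Step 4
Reactants: 5 2-(2-isopropyl-4-methoxy-5-methylphenoxy)-6-isopropyl-3-methyl-1,4-benzoquinone
Product: 6 2-(2-isopropyl-4-methoxy-5-methylphenoxy)-6-isopropyl-3-methylbenzene-1,4-diol
Conditions: Na2S2O4, THF/H2O, rt, Ar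
Reagents that add atoms: none
Why: Dithionite reduction of a quinone to its hydroquinone is fast and leaves aryl ethers untouched.

Step 5
Reactants: 6 2-(2-isopropyl-4-methoxy-5-methylphenoxy)-6-isopropyl-3-methylbenzene-1,4-diol
Product: 7 2-(2-isopropyl-4-methoxy-5-methylphenoxy)-6-isopropyl-4-methoxy-3-methylphenol (ArOH)
Conditions: MeI (1.05 equiv), K2CO3 (1.1 equiv), acetone, rt, Ar
Reagents that add atoms: iodomethane, CI
Why: Williamson ether synthesis with one equivalent of MeI should methylate the OH flanked by methyl and hydrogen, because the other OH is buried between the isopropyl and the aryloxy group.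

Step 6
Reactants: 7 ArOH; 8 trichloroethylene
Product: 10 (E)-1,2-dichlorovinyl ether ArO-C(Cl)=CHCl, via dichloroacetylene 9 (not isolated)
Conditions: K2CO3, DMF, 70 °C
Reagents that add atoms: none
Why: Base-induced dehydrochlorination of 8 to 9 followed by anti addition of the phenoxide and a proton (net nucleophilic vinylic substitution) should give the E dichlorovinyl ether, and the slim linear electrophile should reach even this doubly ortho-substituted phenoxide.

Step 7
Reactants: 10 (E)-1,2-dichlorovinyl ether ArO-C(Cl)=CHCl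
Product: 13 3-(ArO)prop-2-ynal, via chloroethynyl ether 11 (not isolated), via lithium acetylide 12 (not isolated)
Conditions: n-BuLi (2.2 equiv), THF, −78 to −40 °C; DMF, −78 to 0 °C; reverse quench into aq. KH2PO4
Reagents that add atoms: N,N-dimethylformamide, CN(C)C=O
Why: Dehydrochlorination of 10 to 11, chlorine–lithium exchange to 12 and formylation of the acetylide with DMF is the standard way from dichlorovinyl ethers to substituted ynol ethers, and the buffered reverse quench should keep the liberated dimethylamine from adding to the ynal.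

Step 8
Reactants: 14 isobutyraldehyde (2-methylpropanal); 15 diethyl (2-oxobutyl)phosphonate
Product: 16 (E)-6-methylhept-4-en-3-one
Conditions: NaH, THF, 0 °C; then 14, 0 °C to rt
Reagents that add atoms: none
Why: Horner–Wadsworth–Emmons olefination with a stabilised beta-ketophosphonate anion should give the E enone.

Step 9
Reactants: 16 (E)-6-methylhept-4-en-3-one
Product: 17 (2Z,4E)-3-(tert-butyldimethylsilyloxy)-6-methylhepta-2,4-diene
Conditions: LiN(iPr)2, THF/DMPU, −78 °C; TBSCl, −78 °C to rt
Reagents that add atoms: tert-butyldimethylsilyl chloride, CC(C)(C)[Si](C)(C)Cl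
Why: Kinetic alpha-prime deprotonation of the enone at the ethyl CH2 and O-silylation of the cross-conjugated enolate should give the 2-silyloxydiene, the polar cosolvent favouring the Z enol ether whose methyl group points outward in the s-cis diene.

Step 10
Reactants: 13 3-(ArO)prop-2-ynal; 17 (2Z,4E)-3-(tert-butyldimethylsilyloxy)-6-methylhepta-2,4-diene
Product: 19 2-(ArO)-4-(tert-butyldimethylsilyloxy)-6-isopropyl-3-methylbenzaldehyde, via cyclohexadiene adduct 18 (not isolated)
Conditions: 17 (1.1 equiv), PhMe (1 M), 110 °C, sealed tube; then DDQ (1.2 equiv), 0 °C to rt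
Reagents that add atoms: none
Why: Thermal, concerted but asynchronous normal-electron-demand Diels–Alder cycloaddition: the enol ether terminus C5 of 17 (largest HOMO coefficient) bonds to the aryloxy-bearing alkyne carbon C6 of 13 (largest LUMO coefficient, beta to the formyl group) while C2 bonds to C1. The closest known reaction type is the cycloaddition of 2-silyloxy-1,3-dienes to acetylenic aldehydes, ketones or esters followed by DDQ dehydrogenation of the cyclohexa-1,4-diene to the arene. Ring C is closed as a six-membered carbocycle in an intermolecular suprafacial [4+2] mode, with no tether needed. Because methyl and isopropyl both point outward in the s-cis diene, the two stereocentres of 18 are set cis (racemic), and both are erased when DDQ removes the two doubly allylic hydrogens. The regioselectivity needed (formyl para to silyloxy, aryloxy next to methyl) is secured because the 2-silyloxy donor of the diene and the push-pull polarisation of the ynal act in the same sense, while the directing effects of the two alkyl termini cancel. Chemoselectivity for the triple bond over the formyl C=O is secured by leaving out any Lewis acid, the aryl ynol ether has no beta hydrogen for retro-ene loss to a ketene at 110 °C, and DDQ at 0 °C is consumed by the far better hydride donor 18 before it can attack the electron-rich rings A and B.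

Step 11
Reactants: 19 2-(ArO)-4-(tert-butyldimethylsilyloxy)-6-isopropyl-3-methylbenzaldehyde
Product: 22 2-(ArO)-6-isopropyl-3-methylbenzene-1,4-diol, via hydroxy aldehyde 20 (not isolated), via aryl formate 21 (not isolated)
Conditions: NaOH, THF/MeOH/H2O, 0 °C, Ar; then 30% H2O2 (1.1 equiv), 0 °C to rt; aq. HCl
Reagents that add atoms: hydrogen peroxide, OO
Why: Hydroxide should first cleave the base-labile 4-formylaryl silyl ether, and Dakin oxidation of 20 (hydroperoxide addition, 1,2-aryl shift driven by the para phenoxide, hydrolysis of formate 21) should then replace the formyl group on C1 by OH.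

Step 12
Reactants: 22 2-(ArO)-6-isopropyl-3-methylbenzene-1,4-diol
Product: 23 2-(ArO)-6-isopropyl-3-methyl-1,4-benzoquinone (CNP0335608.0)
Conditions: Ag2O, MgSO4, Et2O, rt
Reagents that add atoms: none
Why: Mild oxidation of a hydroquinone to the quinone with Ag2O should touch neither the fully etherified rings A and B nor the aryloxy substituent on ring C.

Compound list
1 | 4-bromo-2-isopropyl-5-methylphenol | Cc1cc(O)c(C(C)C)cc1Br | starting material
2 | 2-isopropyl-4-methoxy-5-methylphenol | COc1cc(C(C)C)c(O)cc1C | intermediate
3 | 2-bromo-6-isopropyl-4-methoxy-3-methylphenol (not isolated) | COc1cc(C(C)C)c(O)c(Br)c1C | intermediate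
4 | 2-bromo-6-isopropyl-3-methyl-1,4-benzoquinone | CC1=C(Br)C(=O)C(C(C)C)=CC1=O | intermediate
5 | 2-(2-isopropyl-4-methoxy-5-methylphenoxy)-6-isopropyl-3-methyl-1,4-benzoquinone | COc1cc(C(C)C)c(OC2=C(C)C(=O)C=C(C(C)C)C2=O)cc1C | intermediate
6 | 2-(2-isopropyl-4-methoxy-5-methylphenoxy)-6-isopropyl-3-methylbenzene-1,4-diol | COc1cc(C(C)C)c(Oc2c(C)c(O)cc(C(C)C)c2O)cc1C | intermediate
7 | 2-(2-isopropyl-4-methoxy-5-methylphenoxy)-6-isopropyl-4-methoxy-3-methylphenol (ArOH) | COc1cc(C(C)C)c(Oc2c(C)c(OC)cc(C(C)C)c2O)cc1C | intermediate
8 | trichloroethylene | ClC=C(Cl)Cl | starting material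
9 | dichloroacetylene (not isolated) | ClC#CCl | intermediate
10 | (E)-1,2-dichlorovinyl ether of 7 | COc1cc(C(C)C)c(Oc2c(C)c(OC)cc(C(C)C)c2O/C(Cl)=C\Cl)cc1C | intermediate
11 | chloroethynyl ether of 7 (not isolated) | COc1cc(C(C)C)c(Oc2c(C)c(OC)cc(C(C)C)c2OC#CCl)cc1C | intermediate
12 | lithium (aryloxy)acetylide of 7 (not isolated) | COc1cc(C(C)C)c(Oc2c(C)c(OC)cc(C(C)C)c2OC#C[Li])cc1C | intermediate
13 | 3-(ArO)prop-2-ynal | COc1cc(C(C)C)c(Oc2c(C)c(OC)cc(C(C)C)c2OC#CC=O)cc1C | intermediate
14 | isobutyraldehyde | CC(C)C=O | starting material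
15 | diethyl (2-oxobutyl)phosphonate | CCC(=O)CP(=O)(OCC)OCC | starting material
16 | (E)-6-methylhept-4-en-3-one | CCC(=O)/C=C/C(C)C | intermediate
17 | (2Z,4E)-3-(tert-butyldimethylsilyloxy)-6-methylhepta-2,4-diene | C/C=C(\O[Si](C)(C)C(C)(C)C)/C=C/C(C)C | intermediate
18 | cis-2-(ArO)-4-(tert-butyldimethylsilyloxy)-6-isopropyl-3-methylcyclohexa-1,4-diene-1-carbaldehyde (racemic, not isolated) | COc1cc(C(C)C)c(Oc2c(C)c(OC)cc(C(C)C)c2OC2=C(C=O)[C@@H](C(C)C)C=C(O[Si](C)(C)C(C)(C)C)[C@H]2C)cc1C | intermediate
19 | 2-(ArO)-4-(tert-butyldimethylsilyloxy)-6-isopropyl-3-methylbenzaldehyde | COc1cc(C(C)C)c(Oc2c(C)c(OC)cc(C(C)C)c2Oc2c(C)c(O[Si](C)(C)C(C)(C)C)cc(C(C)C)c2C=O)cc1C | intermediate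
20 | 2-(ArO)-4-hydroxy-6-isopropyl-3-methylbenzaldehyde (not isolated) | COc1cc(C(C)C)c(Oc2c(C)c(OC)cc(C(C)C)c2Oc2c(C)c(O)cc(C(C)C)c2C=O)cc1C | intermediate
21 | 2-(ArO)-4-hydroxy-6-isopropyl-3-methylphenyl formate (not isolated) | COc1cc(C(C)C)c(Oc2c(C)c(OC)cc(C(C)C)c2Oc2c(C)c(O)cc(C(C)C)c2OC=O)cc1C | intermediate
22 | 2-(ArO)-6-isopropyl-3-methylbenzene-1,4-diol | COc1cc(C(C)C)c(Oc2c(C)c(OC)cc(C(C)C)c2Oc2c(C)c(O)cc(C(C)C)c2O)cc1C | intermediate
23 | 2-(ArO)-6-isopropyl-3-methyl-1,4-benzoquinone (CNP0335608.0) | COc1cc(C(C)C)c(Oc2c(C)c(OC)cc(C(C)C)c2OC2=C(C)C(=O)C=C(C(C)C)C2=O)cc1C | target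

Total step count: 12. Longest linear sequence: 10 (steps 1 to 7, then 10 to 12). Steps 8 and 9 form the diene branch.

Steps most likely to fail

Step 10. The cycloaddition may be too slow, because the aryloxy donor raises the LUMO of the ynal. Thermal decay of 13, or attack of the silyl enol ether on the formyl group, could then take over. The fallback sets out from 13 and comes back at 19. It replaces 17 by a far more nucleophilic 1-amino-3-silyloxydiene that reacts in a stepwise polar manner and needs no oxidant.
- 3-Methylbut-1-yne is lithiated with n-BuLi and acylated with N-methoxy-N-methylpropanamide to 6-methylhept-4-yn-3-one F1.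
- Conjugate addition of dimethylamine gives (E)-5-(dimethylamino)-6-methylhept-4-en-3-one F2.
- KN(SiMe3)2 and then TBSCl give (2Z,4E)-3-(tert-butyldimethylsilyloxy)-5-(dimethylamino)-6-methylhepta-2,4-diene F3.
- F3 and 13 should combine at or below rt by a Michael–Mannich [4+2] sequence to the amino cyclohexadiene adduct F4.
- Once 13 is used up, F4 is treated with acetic acid, loses dimethylamine in a 1,4-elimination and gives 19.

Step 7. Water or the liberated dimethylamine may add to the strongly electrophilic ynal during the quench and expel the aryloxy group. The fallback sets out from 10 and comes back at 13. Acetylide 12 is made as before but trapped with paraformaldehyde to give 3-(ArO)prop-2-yn-1-ol F5. This alcohol can be purified and is then oxidised under neutral, anhydrous conditions with MnO2 in CH2Cl2.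

Step 11. Peroxide addition to the doubly ortho-substituted aldehyde may be slow. The electron-rich hydroquinone may also be oxidised further by alkaline peroxide, giving the quinone and then its epoxide. The fallback sets out from 19 and comes back at 23, and it avoids basic peroxide altogether.
- Baeyer–Villiger oxidation of the silyl-protected aldehyde with mCPBA in NaHCO3-buffered CH2Cl2 gives 2-(ArO)-4-(tert-butyldimethylsilyloxy)-6-isopropyl-3-methylphenyl formate F6.
- KHCO3 in MeOH cleaves the formate to 2-(ArO)-4-(tert-butyldimethylsilyloxy)-6-isopropyl-3-methylphenol F7.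
- PhI(OAc)2 in aqueous MeCN oxidises this 4-silyloxyphenol directly to 23 with loss of the silyl group.

Further compounds
F1 | step 10 | 6-methylhept-4-yn-3-one | CCC(=O)C#CC(C)C
F2 | step 10 | (E)-5-(dimethylamino)-6-methylhept-4-en-3-one | CCC(=O)/C=C(/N(C)C)C(C)C
F3 | step 10 | (2Z,4E)-3-(tert-butyldimethylsilyloxy)-5-(dimethylamino)-6-methylhepta-2,4-diene | C/C=C(\O[Si](C)(C)C(C)(C)C)/C=C(/N(C)C)C(C)C
F4 | step 10 | 2-(ArO)-4-(tert-butyldimethylsilyloxy)-6-(dimethylamino)-6-isopropyl-3-methylcyclohexa-1,4-diene-1-carbaldehyde (mixture of diastereomers) | COc1cc(C(C)C)c(Oc2c(C)c(OC)cc(C(C)C)c2OC2=C(C=O)C(C(C)C)(N(C)C)C=C(O[Si](C)(C)C(C)(C)C)C2C)cc1C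
F5 | step 7 | 3-(ArO)prop-2-yn-1-ol | COc1cc(C(C)C)c(Oc2c(C)c(OC)cc(C(C)C)c2OC#CCO)cc1C
F6 | step 11 | 2-(ArO)-4-(tert-butyldimethylsilyloxy)-6-isopropyl-3-methylphenyl formate | COc1cc(C(C)C)c(Oc2c(C)c(OC)cc(C(C)C)c2Oc2c(C)c(O[Si](C)(C)C(C)(C)C)cc(C(C)C)c2OC=O)cc1C
F7 | step 11 | 2-(ArO)-4-(tert-butyldimethylsilyloxy)-6-isopropyl-3-methylphenol | COc1cc(C(C)C)c(Oc2c(C)c(OC)cc(C(C)C)c2Oc2c(C)c(O[Si](C)(C)C(C)(C)C)cc(C(C)C)c2O)cc1C
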